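Everything rests on cutting the O1–C7 ether bond of ring B. O1 links two fully substituted carbons (C7 and C11), and C7 sits next to the oxygen-bearing C8. This identifies ring B as the product of the C11 hydroxyl attacking the more substituted carbon of a C7–C8 epoxide. One Lewis-acid-promoted 6-endo closure makes O1–C7, closes ring B, sets C7 by inversion and releases the C8 hydroxyl for acetylation. The precursor is an open chain carrying the Z-derived (7R,8S)-epoxide, the (10S)-bromide, the C11 tertiary alcohol and a finished ring A. The all-equatorial C4'–Cl/C5'–Br pair of ring A comes from a bromonium ion generated only on the ring face cis to the side chain.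

Key step: step 14

Remark: ring B is numbered O1, C7 (Me, ring A), C8, C9, C10, C11 (Me2) and ring A is C1' (on C7) to C6'; the target is read as 7S,8S,10S,1'R,4'R,5'R with side chain, Br and Cl all equatorial on ring A, a pattern that direct trans-diaxial bromochlorination of a limonene-type alkene is not expected to give, hence steps 1, 5 and 6.

Step 1
Reactants: 1 (R)-limonene
Product: 2 (1R,2S,4R)-limonene 1,2-oxide (C4'–C5' epoxide, oxygen on the ring face opposite the isopropenyl group)
Conditions: mCPBA, CH2Cl2, 0 °C; crude epoxides, pyrrolidine, H2O, 100 °C; distillation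
Reagents that add atoms: m-chloroperoxybenzoic acid, OOC(=O)c1cccc(Cl)c1
Why: The Prilezhaev epoxidation picks the electron-rich trisubstituted ring alkene but not a face, and the following kinetic separation rests on the Fürst–Plattner rule, since only the other epoxide can be opened trans-diaxially by the amine at its unhindered C5', so that 2, which fixes C4' and C5' relative to C1', is recovered unchanged.

Step 2
Reactants: 2 (1R,2S,4R)-limonene 1,2-oxide
Product: 3 epoxy methyl ketone (acetyl at C1', epoxide oxygen anti to the acetyl group)
Conditions: O3, CH2Cl2–MeOH, −78 °C; Me2S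
Reagents that add atoms: ozone, [O-][O+]=O
Why: Ozonolysis with reductive work-up (Criegee mechanism) cleaves the only remaining alkene and leaves the epoxide and C1' untouched.

Step 3
Reactants: 3 epoxy methyl ketone
Product: 5 epoxy alkyne (ethynyl C7≡C8 at C1'), via enol diethyl phosphate 4 (not isolated)
Conditions: LDA, THF, −78 °C; ClP(O)(OEt)2; LDA (2.3 equiv), −78 to 0 °C; H2O
Reagents that add atoms: none
Why: In this methyl ketone to terminal alkyne conversion by enol phosphate elimination, kinetic deprotonation at the methyl group spares C1', O-phosphorylation and LDA-induced loss of diethyl phosphate follow, and a trisubstituted epoxide tolerates LDA below 0 °C.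

Step 4
Reactants: 5 epoxy alkyne; 6 ethyl chloroformate
Product: 8 epoxy ynoate (ethyl ester C9 on C8), via lithium acetylide 7 (not isolated)
Conditions: n-BuLi, THF, −78 °C; 6, −78 to −20 °C
Reagents that add atoms: ethyl chloroformate (6), CCOC(=O)Cl
Why: Deprotonation of the terminal alkyne and C-acylation of the acetylide with a chloroformate is standard and faster than any attack on the hindered epoxide at this temperature.

Step 5
Reactants: 8 epoxy ynoate
Product: 9 trans-diaxial bromohydrin ynoate (tertiary Br at C4' on the side-chain face, OH at C5' on the opposite face)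
Conditions: 48% aq. HBr (1.2 equiv), Et2O, −10 °C
Reagents that add atoms: hydrogen bromide, Br
Why: In this acid-mediated epoxide opening the Markovnikov preference (tertiary C4') and the Fürst–Plattner preference (trans-diaxial product) coincide for this epoxide face, so bromide enters C4' with inversion and leaves the C5' hydroxyl antiperiplanar to it.

Step 6
Reactants: 9 trans-diaxial bromohydrin ynoate
Product: 10 bromochloro ynoate ((1'R,4'R,5'R) ring A: Cl on C4' anti and Br on C5' syn to the side chain, all equatorial, methyl axial)
Conditions: SOCl2, pyridine, CH2Cl2, −20 to 0 °C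
Reagents that add atoms: thionyl chloride, O=S(Cl)Cl
Why: This is a deoxychlorination with neighbouring-group participation by bromine, in which loss of the chlorosulfite is assisted by the antiperiplanar C4'–Br bond, the bromonium ion can therefore form only on the face cis to the side chain, and chloride opens it at tertiary C4' from the other face through the half-chair that holds the slim alkynyl group axial, inverting both carbons to 4'R,5'R.

Step 7
Reactants: 10 bromochloro ynoate
Product: 11 ethyl (Z)-enoate (methyl on C7, ring A cis to the ester)
Conditions: MeLi (2.2 equiv), CuI (1.1 equiv), THF, 0 °C; 10, −78 °C; aq. NH4Cl at −78 °C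
Reagents that add atoms: lithium dimethylcuprate (from methyllithium, [Li]C, and CuI), [Li+].C[Cu-]C
Why: Syn-carbocupration of an alkynoate followed by cold protonation puts methyl and hydrogen on the same side, which makes ring A and the ester cis (Z), while the secondary bromide and tertiary chloride are inert to the cuprate at −78 °C.

Step 8
Reactants: 11 ethyl (Z)-enoate
Product: 12 (Z)-allylic alcohol (C9 hydroxyl)
Conditions: DIBAL-H (2.5 equiv), CH2Cl2, −78 °C
Reagents that add atoms: none
Why: DIBAL-H reduces the enoate in the 1,2 sense to the allylic alcohol without touching alkene geometry or alkyl halides.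

Step 9
Reactants: 12 (Z)-allylic alcohol
Product: 13 (Z)-allylic bromide (used crude)
Conditions: CBr4, PPh3, CH2Cl2, −30 °C
Reagents that add atoms: carbon tetrabromide, BrC(Br)(Br)Br
Why: The Appel reaction displaces the primary allylic oxyphosphonium group by SN2 at low temperature, which keeps the Z geometry.

Step 10
Reactants: 13 (Z)-allylic bromide; 14 1-bromo-2-methylprop-1-ene
Product: 16 (7Z)-skipped diene (C7=C8 and C10=C11), via 2-methylprop-1-enylmagnesium bromide 15 (not isolated)
Conditions: 14, Mg, THF, reflux; CuI (10 mol %), 13, THF, −40 to −10 °C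
Reagents that add atoms: 1-bromo-2-methylprop-1-ene (14), CC(C)=CBr
Why: The copper-catalysed allyl–vinyl Grignard coupling attacks the primary allylic carbon because the SN2' alternative would build a quaternary C7, and the allylic bromide far outruns the ring A halides.

Step 11
Reactants: 16 (7Z)-skipped diene
Product: 17 (10R)-C10–C11 epoxide
Conditions: D-fructose-derived Shi ketone (30 mol %), Oxone (2KHSO5·KHSO4·K2SO4), K2CO3, Na2B4O7/Na2EDTA buffer, Bu4NHSO4, MeCN–dimethoxymethane, 0 °C
Reagents that add atoms: potassium peroxymonosulfate (KHSO5), [K+].[O-]S(=O)(=O)OO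
Why: In the Shi asymmetric epoxidation the spiro transition state accepts only a small group cis to the vicinal substituent, a demand met by C10=C11 (methyl) but not by C7=C8 (ring A), which gives site selectivity, and the D-fructose-derived ketone sets C10 as R.

Step 12
Reactants: 17 (10R)-C10–C11 epoxide
Product: 18 (10S)-bromohydrin (Br on C10, tertiary OH on C11, Z-alkene C7=C8)
Conditions: Li2NiBr4, THF, 0 °C to rt; pH 7 buffer
Reagents that add atoms: dilithium tetrabromonickelate (Li2NiBr4), [Li+].[Li+].[Ni+2].[Br-].[Br-].[Br-].[Br-]
Why: SN2 epoxide opening by a soft, non-acidic bromide source goes to the less substituted C10 with inversion, turning 10R-oxygen into 10S-bromine and freeing the C11 hydroxyl.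

Step 13
Reactants: 18 (10S)-bromohydrin
Product: 19 epoxy alcohol (7R,8S,10S; ring A cis to C9 on the epoxide)
Conditions: VO(acac)2 (5 mol %), t-BuOOH, 2,6-lutidine (10 mol %), toluene, 0 °C
Reagents that add atoms: tert-butyl hydroperoxide, CC(C)(C)OO
Why: In this hydroxyl-directed epoxidation of a bishomoallylic alcohol the C11 vanadate delivers oxygen to the alkene face over which the C9–C11 arm folds, and with one C9–H held in the alkene plane by allylic 1,3-strain against ring A and the C10–Br bond anti to both C8 and the C11 oxygen this is the face giving the (7R,8S)-epoxide, while the lutidine buffer holds back ring closure.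

Step 14
Reactants: 19 epoxy alcohol
Product: 20 caespitol
Conditions: BF3·OEt2 (20 mol %), CH2Cl2, −78 to −40 °C
Reagents that add atoms: none
Why: BF3 binds the epoxide oxygen, the C7–O bond lengthens because C7 (Me, ring A, C8) carries positive charge far better than secondary C8, and the C11 hydroxyl adds to C7 on the face opposite the leaving oxygen before losing its proton; the closest known reaction type is the acid-promoted endo cyclisation of a 4,5-epoxy alcohol at the tertiary carbon of a trisubstituted epoxide. Ring B closes in the 6-endo-tet mode, the rival being 5-exo-tet attack at C8 to a tetrahydrofuran. C7 is the only new stereocentre and becomes S by inversion of the (7R)-epoxide carbon, that is through the Z geometry from step 7 and the face chosen in step 13, while C8 keeps its oxygen and C10 is not touched. The step needs regioselectivity, which the substrate supports through the fully alkylated C7 and through the C10 bromine, which withdraws electrons from C8 more than from C7 and makes the hydroxyl a weak nucleophile, so that bond making lags behind C7–O bond breaking. A strictly anti closure first gives the chair with ring A axial and the C8 oxygen equatorial, which relaxes by ring flip to the stable chair (ring A and Br equatorial, OH axial), so a strong Lewis acid in a non-coordinating solvent at low temperature is chosen to keep the transition state cation-like. The ring A halides and the C10 bromide are inert to catalytic BF3·OEt2 at this temperature.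

Step 15
Reactants: 20 caespitol
Product: 21 acetylcaespitol
Conditions: Ac2O, DMAP, Et3N, CH2Cl2, rt
Reagents that add atoms: acetic anhydride, CC(=O)OC(C)=O
Why: DMAP-catalysed acylation esterifies the hindered axial C8 hydroxyl, the only hydroxyl present, without touching any stereocentre.

Compound list
1 | (R)-limonene | CC(=C)[C@@H]1CCC(C)=CC1 | starting material
2 | (1R,2S,4R)-limonene 1,2-oxide, oxygen anti to isopropenyl | CC(=C)[C@@H]1CC[C@@]2(C)O[C@H]2C1 | intermediate
3 | epoxy methyl ketone, oxygen anti to acetyl | CC(=O)[C@@H]1CC[C@@]2(C)O[C@H]2C1 | intermediate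
4 | enol diethyl phosphate of 3 (terminal methylene isomer) | C=C(OP(=O)(OCC)OCC)[C@@H]1CC[C@@]2(C)O[C@H]2C1 | intermediate
5 | epoxy alkyne | C#C[C@@H]1CC[C@@]2(C)O[C@H]2C1 | intermediate
6 | ethyl chloroformate | CCOC(=O)Cl | starting material
7 | lithium acetylide of 5 | [Li]C#C[C@@H]1CC[C@@]2(C)O[C@H]2C1 | intermediate
8 | epoxy ynoate | CCOC(=O)C#C[C@@H]1CC[C@@]2(C)O[C@H]2C1 | intermediate
9 | trans-diaxial bromohydrin ynoate (C4' Br syn, C5' OH anti to side chain) | CCOC(=O)C#C[C@@H]1CC[C@](C)(Br)[C@@H](O)C1 | intermediate
10 | (1'R,4'R,5'R)-bromochloro ynoate | CCOC(=O)C#C[C@@H]1CC[C@@](C)(Cl)[C@H](Br)C1 | intermediate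
11 | ethyl (Z)-enoate | CCOC(=O)/C=C(/C)[C@@H]1CC[C@@](C)(Cl)[C@H](Br)C1 | intermediate
12 | (Z)-allylic alcohol | OC/C=C(/C)[C@@H]1CC[C@@](C)(Cl)[C@H](Br)C1 | intermediate
13 | (Z)-allylic bromide | BrC/C=C(/C)[C@@H]1CC[C@@](C)(Cl)[C@H](Br)C1 | intermediate
14 | 1-bromo-2-methylprop-1-ene | CC(C)=CBr | starting material
15 | 2-methylprop-1-enylmagnesium bromide | CC(C)=C[Mg]Br | intermediate
16 | (7Z)-skipped diene | CC(C)=CC/C=C(/C)[C@@H]1CC[C@@](C)(Cl)[C@H](Br)C1 | intermediate
17 | (10R)-C10–C11 epoxide | CC1(C)O[C@@H]1C/C=C(/C)[C@@H]2CC[C@@](C)(Cl)[C@H](Br)C2 | intermediate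
18 | (10S)-bromohydrin with Z-alkene | CC(C)(O)[C@@H](Br)C/C=C(/C)[C@@H]1CC[C@@](C)(Cl)[C@H](Br)C1 | intermediate
19 | (7R,8S,10S)-epoxy alcohol, key-step precursor | CC(C)(O)[C@@H](Br)C[C@@H]1O[C@]1(C)[C@@H]1CC[C@@](C)(Cl)[C@H](Br)C1 | intermediate
20 | caespitol | O[C@H]1C[C@H](Br)C(C)(C)O[C@@]1(C)[C@@H]1CC[C@@](C)(Cl)[C@H](Br)C1 | intermediate
21 | acetylcaespitol | CC(=O)O[C@H]1C[C@H](Br)C(C)(C)O[C@@]1(C)[C@@H]1CC[C@@](C)(Cl)[C@H](Br)C1 | target

Total step count: 15. Longest linear sequence: 15 steps, from (R)-limonene 1 to 21.

Steps most likely to fail

Step 14. Attack of the hydroxyl at C8 (5-exo closure) or a 1,2-hydride shift from C8 to C7 may outrun the 6-endo closure, because the anti trajectory has to pass through a crowded ring conformation. The fallback closes ring B at its other ether bond. It sets out from allylic alcohol 12.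
- Sharpless asymmetric epoxidation (Ti(OiPr)4, L-(+)-diethyl tartrate, t-BuOOH, 4 Å sieves, CH2Cl2, −20 °C) should give the (7R,8S)-epoxy alcohol F1.
- Tf2O and 2,6-lutidine at −78 °C give the primary triflate F2.
- Grignard reagent 15 with CuI displaces the triflate to give the epoxy alkene F3.
- Dilute HClO4 in aqueous THF opens F3 with water at tertiary C7, with inversion, to the (7S,8S)-diol F4.
- Bromoetherification of F4 with 2,4,4,6-tetrabromocyclohexa-2,5-dienone in MeNO2 lets the C7 hydroxyl attack C11 of the C10–C11 bromonium ion (6-endo, Markovnikov, chair with Br equatorial). This comes back to the route at caespitol 20.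

Step 6. Chloride may capture the bromonium ion at the secondary carbon, or HBr may be lost from the tertiary bromide before ionisation. The fallback sets out from bromohydrin 9 and comes back at 10. Capture at C5' gives the trans-diaxial C4'-bromide C5'-chloride F5, in which each halogen already sits on its final ring face. Heating F5 in toluene, or warming it in (CF3)2CHOH, should bring about the diaxial-to-diequatorial 1,2-interchange of vicinal halogens. This dyotropic shift is known for steroidal dihalides; here a tertiary bromide is traded for a tertiary chloride, but the axial methyl in 10 offsets much of that gain, so the interchange may stop at an equilibrium mixture from which 10 is separated.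

Step 13. The facial bias may be weak, or vanadium may promote premature ring closure of the epoxy alcohol. The fallback gives up direction by the hydroxyl. It sets out from 18.
- TMSOTf and 2,6-lutidine give the trimethylsilyl ether F6.
- Metal-free epoxidation with dimethyldioxirane in acetone at −20 °C gives both epoxides.
- Chromatography isolates the silylated (7R,8S)-epoxide F7.
- Et3N·3HF in THF at 0 °C removes the silyl group and comes back to the route at 19.

Further compounds
F1 | step 14 | (7R,8S)-epoxy alcohol with C9 hydroxyl | OC[C@@H]1O[C@]1(C)[C@@H]1CC[C@@](C)(Cl)[C@H](Br)C1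
F2 | step 14 | primary triflate of F1 | O=S(=O)(OC[C@@H]1O[C@]1(C)[C@@H]1CC[C@@](C)(Cl)[C@H](Br)C1)C(F)(F)F
F3 | step 14 | (7R,8S)-epoxy alkene with C10=C11 | CC(C)=CC[C@@H]1O[C@]1(C)[C@@H]1CC[C@@](C)(Cl)[C@H](Br)C1
F4 | step 14 | (7S,8S)-diol with C10=C11 | CC(C)=CC[C@H](O)[C@@](C)(O)[C@@H]1CC[C@@](C)(Cl)[C@H](Br)C1
F5 | step 6 | trans-diaxial C4'-bromide C5'-chloride ynoate | CCOC(=O)C#C[C@@H]1CC[C@](C)(Br)[C@@H](Cl)C1
F6 | step 13 | C11 trimethylsilyl ether of 18 | CC(C)(O[Si](C)(C)C)[C@@H](Br)C/C=C(/C)[C@@H]1CC[C@@](C)(Cl)[C@H](Br)C1
F7 | step 13 | C11 trimethylsilyl ether of 19 | CC(C)(O[Si](C)(C)C)[C@@H](Br)C[C@@H]1O[C@]1(C)[C@@H]1CC[C@@](C)(Cl)[C@H](Br)C1
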